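**Strategy.** Ring A is cut by a [3+3] disconnection into the C2–C3–C4 unit and the C1–C10–C5 unit that ring B already carries. The key step joins them in one flask: a malonate-bearing phosphorus ylide olefinates the C1 aldehyde (Z) and the tethered malonate carbanion then adds to C5 of the ring B enone, forming C1–C2 and C4–C5 and closing ring A. It exploits the 1,3-relationship of C1 and C5 across quaternary C10 and the C7 carbonyl that makes C5 electrophilic. The precursor is a 4-formyl-4-methylcyclohexenone (ring B with the C9 side chain, from an auxiliary-controlled Diels-Alder reaction) plus a three-carbon phosphonium malonate.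

Key step: step 6

Assumption: the (2S,5S) auxiliary is taken to expose the diene face that leads to (1R,6S)-9 (otherwise its (2R,5R) enantiomer is used, all else unchanged), and 10 is taken as purchasable; labdane numbering (C1–C20) and α/β face descriptors are used for all intermediates.

Step 1
Reactants: 1 (2S,5S)-2,5-diphenylpyrrolidine; 2 (E)-4-methoxybut-3-en-2-one
Product: 3 (E)-4-[(2S,5S)-2,5-diphenylpyrrolidin-1-yl]but-3-en-2-one
Conditions: MeOH, 50 °C
Reagents that add atoms: none
Why: Conjugate addition–elimination of the secondary amine on the β-methoxy enone (vinylogous transamidation) should give the E vinylogous amide with loss of methanol, and no stereocenter is formed.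

Step 2
Reactants: 3 vinylogous amide
Product: 4 (2S,5S)-1-[(1E)-3-(tert-butyldimethylsilyloxy)buta-1,3-dien-1-yl]-2,5-diphenylpyrrolidine
Conditions: KN(SiMe3)2, THF, −78 °C; then TBSCl, −78 °C to rt
Reagents that add atoms: tert-butyldimethylsilyl chloride, CC(C)(C)[Si](C)(C)Cl
Why: O-silylation of the potassium enolate of a vinylogous amide is the standard entry to 1-amino-3-silyloxy dienes, the E enamine geometry is kept and no stereocenter is formed.

Step 3
Reactants: 5 3-(tert-butyldiphenylsilyloxy)propanal; 6 2-(triphenylphosphoranylidene)propanal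
Product: 7 (2E)-5-(tert-butyldiphenylsilyloxy)-2-methylpent-2-enal
Conditions: toluene, 90 °C
Reagents that add atoms: none
Why: Wittig olefination with a stabilised ylide should give the E trisubstituted enal, the geometry that later places C1 trans and C20 cis to the C9 side chain.

Step 4
Reactants: 7 E enal; 4 chiral amino silyloxy diene
Product: 9 (1R,6S)-6-[2-(tert-butyldiphenylsilyloxy)ethyl]-1-methyl-4-oxocyclohex-2-ene-1-carbaldehyde, via Diels-Alder cycloadduct 8 (not isolated)
Conditions: toluene, 70 °C; then 1 M HCl, THF, 0 °C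
Reagents that add atoms: none
Why: Normal-demand Diels-Alder reaction in which the amino terminus of the diene bonds to the enal α-carbon (C10) and the CH2 terminus to the β-carbon (C9), the suprafacial addition carrying the E geometry into the C9/C10 relative configuration (CHO trans, CH3 cis to the C9 chain) while the C2-symmetric auxiliary shields one diene face and so fixes the absolute configuration, after which acid hydrolysis of the silyl enol ether and β-elimination of the amine unveil the C5=C6–C7=O enone.

Step 5
Reactants: 10 dimethyl 2-(2-bromoethyl)malonate; 11 triphenylphosphine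
Product: 12 [3,3-bis(methoxycarbonyl)propyl]triphenylphosphonium bromide
Conditions: MeCN, reflux
Reagents that add atoms: none
Why: SN2 alkylation of PPh3 by the primary bromide under neutral conditions should give the phosphonium salt without touching the malonate, and no stereocenter is formed.

Step 6
Reactants: 9 ring B aldehyde enone; 12 phosphonium malonate
Product: 15 dimethyl 12-(tert-butyldiphenylsilyloxy)-7-(trimethylsilyloxy)-13,14,15,16,17-pentanor-5β-labda-1,6-diene-18,19-dioate (cis-fused silyl enol ether), via ylide malonate dianion 13 (not isolated), via Z-alkenyl malonate 14 (not isolated)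
Conditions: 12 added to NaN(SiMe3)2 (2.1 equiv), THF, −78 to 0 °C; then 9, −78 °C to rt; then TMSCl, Et3N, 0 °C
Reagents that add atoms: trimethylsilyl chloride, C[Si](C)(C)Cl
Why: Double deprotonation of 12 (inverse addition, so that the mono-anion does not close to the cyclopropane) gives the salt-free ylide 13, whose non-stabilised ylide carbon C2 olefinates the neopentyl C1 aldehyde of 9 under kinetic control to the Z alkene 14, while the soft malonate centre C4 is spared because its addition to the aldehyde is reversible and its intermolecular addition to the hindered enone is slow. In 14 the Z double bond holds the sodium malonate over C5, and Michael addition to the C5=C6–C7=O enone closes ring A; silylation of the resulting C7 enolate drives this reversible step and records the enolate regiochemistry for step 7. The closest known reaction type is the tandem Wittig olefination/intramolecular Michael addition, used here as a [3+3] annulation of a 1,3-dinucleophile (C2, C4) onto a 1,3-dielectrophile (C1, C5). Ring A closes in the 6-exo-trig mode, ring B being already present. The only new stereocenter is C5, set by the tether, which can reach only the face of C5 syn to C1 and so should give the cis ring fusion (5β-H); this centre is cleared on purpose in step 7 and reset in step 11. The step needs chemoselectivity (ylide for the aldehyde over the ketone, malonate for C5 only) and Z selectivity, secured by the stoichiometry, the salt-free ylide and the fact that C4 can reach no electrophile other than C5 through a six-membered transition state.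

Step 7
Reactants: 15 cis-fused silyl enol ether
Product: 16 dimethyl 12-(tert-butyldiphenylsilyloxy)-7-oxo-13,14,15,16,17-pentanorlabda-1,5-diene-18,19-dioate
Conditions: Pd(OAc)2 (1.1 equiv), MeCN, rt
Reagents that add atoms: none
Why: Saegusa–Ito oxidation, in which the regiodefined C6=C7 silyl enol ether is palladated at C6 by divalent palladium and β-hydride loss from C5 gives the C5=C6–C7=O enone and zerovalent palladium, which removes the cis ring-fusion centre so that C5 can be reset later.

Step 8
Reactants: 16 dienone diester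
Product: 17 dimethyl 12-(tert-butyldiphenylsilyloxy)-7-oxo-13,14,15,16-tetranorlabda-1,5-diene-18,19-dioate (8α-CH3)
Conditions: LiN(i-Pr)2, THF, −78 °C; then MeI
Reagents that add atoms: iodomethane, CI
Why: Kinetic α′-deprotonation of the enone (C8 is the only enolisable position, C4 and C10 being quaternary) followed by C-methylation installs C17, the methyl being expected to enter anti to the C9 chain, although this centre becomes sp2 again in step 9.

Step 9
Reactants: 17 8-methyl enone
Product: 18 dimethyl 12-(tert-butyldiphenylsilyloxy)-7-(trifluoromethylsulfonyloxy)-13,14,15,16-tetranorlabda-1,5,7-triene-18,19-dioate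
Conditions: KN(SiMe3)2, THF, −78 °C; then PhNTf2
Reagents that add atoms: N-phenylbis(trifluoromethanesulfonimide), O=S(=O)(N(c1ccccc1)S(=O)(=O)C(F)(F)F)C(F)(F)F
Why: O-triflation of the cross-conjugated α′-enolate, which can form only towards C8, fixes the C7=C8 double bond regiospecifically, and no stereocenter is formed.

Step 10
Reactants: 18 dienyl triflate
Product: 19 dimethyl 12-(tert-butyldiphenylsilyloxy)-13,14,15,16-tetranorlabda-1,5,7-triene-18,19-dioate
Conditions: Pd(OAc)2 (5 mol %), PPh3, HCO2H, Bu3N, DMF, 60 °C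
Reagents that add atoms: none
Why: Palladium-catalysed formate reduction of the dienyl triflate (oxidative addition, formate-to-hydride exchange, reductive elimination) should give the homoannular 5,7-diene without touching the esters or the silyl ether.

Step 11
Reactants: 19 1,5,7-triene
Product: 20 dimethyl 12-(tert-butyldiphenylsilyloxy)-13,14,15,16-tetranorlabd-7-ene-18,19-dioate (5α-H)
Conditions: H2 (1 atm), skeletal Ni (W-2), EtOAc, rt
Reagents that add atoms: none
Why: Catalytic hydrogenation should saturate the unhindered cis C1=C2 bond and, as with 5,7-diene sterols, the C5=C6 bond of the conjugated diene while the trisubstituted C7=C8 bond survives, hydrogen reaching C5 from the α face opposite the angular C10 methyl and so setting the trans ring fusion.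

Step 12
Reactants: 20 geminal diester
Product: 21 methyl 12-(tert-butyldiphenylsilyloxy)-13,14,15,16,18-pentanorlabd-7-en-19-oate (C4 epimers)
Conditions: LiCl, H2O, DMSO, 150 °C
Reagents that add atoms: none
Why: Krapcho dealkoxycarbonylation (chloride SN2 at a methyl ester, loss of CO2, protonation) removes one ester of the now non-allylic malonate, and the C4 epimer mixture is of no consequence because C4 is planarised in step 13.

Step 13
Reactants: 21 mono ester
Product: 22 methyl 12-(tert-butyldiphenylsilyloxy)-13,14,15,16-tetranorlabd-7-en-19-oate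
Conditions: LiN(i-Pr)2, THF, −78 °C; then MeI, DMPU, −78 to 0 °C
Reagents that add atoms: iodomethane, CI
Why: Ester enolate alkylation in which the exocyclic enolate is attacked on its equatorial α face because the β face is screened by the 1,3-diaxial C10 methyl, which should give the quaternary C4 with 4α-CH3 and the axial 4β-CO2CH3.

Step 14
Reactants: 22 labd-7-ene ester
Product: 23 methyl 12-(tert-butyldiphenylsilyloxy)-7α,8α-dihydroxy-13,14,15,16-tetranorlabdan-19-oate
Conditions: OsO4 (5 mol %), NMO, acetone/H2O, rt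
Reagents that add atoms: osmium tetroxide, O=[Os](=O)(=O)=O; N-methylmorpholine N-oxide, C[N+]1([O-])CCOCC1; water, O
Why: Catalytic syn-dihydroxylation of the trisubstituted C7=C8 bond should occur on the α face, the β face being blocked by the axial C10 methyl, which sets C7 (α-OH) and C8 (α-OH, β-CH3) together.

Step 15
Reactants: 23 silyl ether diol
Product: 24 methyl 7α,8α,12-trihydroxy-13,14,15,16-tetranorlabdan-19-oate
Conditions: Bu4NF, THF, rt
Reagents that add atoms: none
Why: Fluoride cleavage of the silyl ether frees the primary C12 hydroxyl without affecting the hindered ester or any stereocenter.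

Step 16
Reactants: 24 triol ester
Product: 25 methyl 7α,8α-dihydroxy-12-iodo-13,14,15,16-tetranorlabdan-19-oate
Conditions: I2, PPh3, imidazole, CH2Cl2, 0 °C
Reagents that add atoms: iodine, [I][I]
Why: Appel-type iodination is selective for the unhindered primary alcohol over the axial secondary and the tertiary hydroxyl at low temperature and limited reagent, and no stereocenter is involved.

Step 17
Reactants: 25 primary iodide
Product: 26 methyl 7α,8α-dihydroxylabda-13(16),14-dien-19-oate
Conditions: buta-1,3-dien-2-ylmagnesium chloride (4 equiv, from chloroprene, Mg, THF), Li2CuCl4 (5 mol %), THF, 0 °C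
Reagents that add atoms: buta-1,3-dien-2-ylmagnesium chloride, C=CC(=C)[Mg]Cl
Why: Copper-catalysed Kumada-type coupling of a primary alkyl iodide with the 2-butadienyl Grignard reagent is a known route to 2-alkyl-1,3-butadienes, the excess reagent covering the two hydroxyls and the hindered axial ester staying inert at 0 °C.

Step 18
Reactants: 26 diene ester
Product: 27 labda-13(16),14-diene-7α,8α,19-triol
Conditions: LiAlH4, THF, 0 °C to reflux
Reagents that add atoms: none
Why: Hydride reduction of the hindered axial methyl ester gives the C19 primary alcohol, the unactivated diene and the stereocenters being untouched.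

Step 19
Reactants: 27 triol; 28 (E)-4-acetoxycinnamic acid
Product: 29 19-O-[(E)-4-acetoxycinnamoyl]labda-13(16),14-diene-7α,8α,19-triol
Conditions: EDC·HCl, DMAP (cat.), CH2Cl2, 0 °C
Reagents that add atoms: none
Why: Steglich esterification with about one equivalent of acid should acylate the primary C19 hydroxyl in preference to the hindered axial secondary C7 and the tertiary C8 hydroxyl, the E alkene being retained.

Step 20
Reactants: 29 aryl acetate
Product: 30 19-O-[(E)-4-hydroxycinnamoyl]labda-13(16),14-diene-7α,8α,19-triol (CNP0254560.2)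
Conditions: K2CO3 (0.2 equiv), MeOH, 0 °C
Reagents that add atoms: none
Why: Base-catalysed methanolysis cleaves the activated aryl acetate much faster than the hindered neopentyl cinnamate, which should free the phenol and give the target.

**Compound list**

1 | (2S,5S)-2,5-diphenylpyrrolidine | N1[C@H](c2ccccc2)CC[C@H]1c1ccccc1 | starting material
2 | (E)-4-methoxybut-3-en-2-one | CO/C=C/C(C)=O | starting material
3 | (E)-4-[(2S,5S)-2,5-diphenylpyrrolidin-1-yl]but-3-en-2-one | CC(=O)/C=C/N1[C@H](c2ccccc2)CC[C@H]1c1ccccc1 | intermediate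
4 | (2S,5S)-1-[(1E)-3-(tert-butyldimethylsilyloxy)buta-1,3-dien-1-yl]-2,5-diphenylpyrrolidine | C=C(O[Si](C)(C)C(C)(C)C)/C=C/N1[C@H](c2ccccc2)CC[C@H]1c1ccccc1 | intermediate
5 | 3-(tert-butyldiphenylsilyloxy)propanal | O=CCCO[Si](c1ccccc1)(c1ccccc1)C(C)(C)C | starting material
6 | 2-(triphenylphosphoranylidene)propanal | CC(C=O)=P(c1ccccc1)(c1ccccc1)c1ccccc1 | starting material
7 | (2E)-5-(tert-butyldiphenylsilyloxy)-2-methylpent-2-enal | O=C/C(C)=C/CCO[Si](c1ccccc1)(c1ccccc1)C(C)(C)C | intermediate
8 | Diels-Alder cycloadduct: 4-(tert-butyldimethylsilyloxy)-6-[2-(tert-butyldiphenylsilyloxy)ethyl]-2-[(2S,5S)-2,5-diphenylpyrrolidin-1-yl]-1-methylcyclohex-3-ene-1-carbaldehyde (C1 and C6 as in 9, amino-bearing carbon undefined) | O=C[C@@]1(C)C(N2[C@H](c3ccccc3)CC[C@H]2c2ccccc2)C=C(O[Si](C)(C)C(C)(C)C)C[C@@H]1CCO[Si](c1ccccc1)(c1ccccc1)C(C)(C)C | intermediate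
9 | (1R,6S)-6-[2-(tert-butyldiphenylsilyloxy)ethyl]-1-methyl-4-oxocyclohex-2-ene-1-carbaldehyde (ring B; CHO = C1, ring C1 = C10, ring C6 = C9) | O=C[C@@]1(C)C=CC(=O)C[C@@H]1CCO[Si](c1ccccc1)(c1ccccc1)C(C)(C)C | intermediate
10 | dimethyl 2-(2-bromoethyl)malonate | COC(=O)C(CCBr)C(=O)OC | starting material
11 | triphenylphosphine | c1ccc(cc1)P(c1ccccc1)c1ccccc1 | starting material
12 | [3,3-bis(methoxycarbonyl)propyl]triphenylphosphonium bromide | COC(=O)C(CC[P+](c1ccccc1)(c1ccccc1)c1ccccc1)C(=O)OC.[Br-] | intermediate
13 | ylide malonate dianion of 12, sodium salt | COC(=O)[C-](CC=P(c1ccccc1)(c1ccccc1)c1ccccc1)C(=O)OC.[Na+] | intermediate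
14 | dimethyl 2-{(2Z)-3-[6-(2-(tert-butyldiphenylsilyloxy)ethyl)-1-methyl-4-oxocyclohex-2-en-1-yl]prop-2-en-1-yl}malonate (ring centres as in 9) | COC(=O)C(C/C=C\[C@@]1(C)C=CC(=O)C[C@@H]1CCO[Si](c1ccccc1)(c1ccccc1)C(C)(C)C)C(=O)OC | intermediate
15 | dimethyl 12-(tert-butyldiphenylsilyloxy)-7-(trimethylsilyloxy)-13,14,15,16,17-pentanor-5β-labda-1,6-diene-18,19-dioate (cis-fused; 9α-H, 10β-CH3) | COC(=O)C1(C(=O)OC)CC=C[C@]2(C)[C@@H](CCO[Si](c3ccccc3)(c3ccccc3)C(C)(C)C)CC(O[Si](C)(C)C)=C[C@H]12 | intermediate
16 | dimethyl 12-(tert-butyldiphenylsilyloxy)-7-oxo-13,14,15,16,17-pentanorlabda-1,5-diene-18,19-dioate | COC(=O)C1(C(=O)OC)CC=C[C@]2(C)[C@@H](CCO[Si](c3ccccc3)(c3ccccc3)C(C)(C)C)CC(=O)C=C12 | intermediate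
17 | dimethyl 12-(tert-butyldiphenylsilyloxy)-7-oxo-13,14,15,16-tetranorlabda-1,5-diene-18,19-dioate (8α-CH3) | COC(=O)C1(C(=O)OC)CC=C[C@]2(C)[C@@H](CCO[Si](c3ccccc3)(c3ccccc3)C(C)(C)C)[C@H](C)C(=O)C=C12 | intermediate
18 | dimethyl 12-(tert-butyldiphenylsilyloxy)-7-(trifluoromethylsulfonyloxy)-13,14,15,16-tetranorlabda-1,5,7-triene-18,19-dioate | COC(=O)C1(C(=O)OC)CC=C[C@]2(C)[C@@H](CCO[Si](c3ccccc3)(c3ccccc3)C(C)(C)C)C(C)=C(OS(=O)(=O)C(F)(F)F)C=C12 | intermediate
19 | dimethyl 12-(tert-butyldiphenylsilyloxy)-13,14,15,16-tetranorlabda-1,5,7-triene-18,19-dioate | COC(=O)C1(C(=O)OC)CC=C[C@]2(C)[C@@H](CCO[Si](c3ccccc3)(c3ccccc3)C(C)(C)C)C(C)=CC=C12 | intermediate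
20 | dimethyl 12-(tert-butyldiphenylsilyloxy)-13,14,15,16-tetranorlabd-7-ene-18,19-dioate (5α-H, trans-fused) | COC(=O)C1(C(=O)OC)CCC[C@]2(C)[C@@H](CCO[Si](c3ccccc3)(c3ccccc3)C(C)(C)C)C(C)=CC[C@@H]12 | intermediate
21 | methyl 12-(tert-butyldiphenylsilyloxy)-13,14,15,16,18-pentanorlabd-7-en-19-oate (C4 epimers) | COC(=O)C1CCC[C@]2(C)[C@@H](CCO[Si](c3ccccc3)(c3ccccc3)C(C)(C)C)C(C)=CC[C@@H]12 | intermediate
22 | methyl 12-(tert-butyldiphenylsilyloxy)-13,14,15,16-tetranorlabd-7-en-19-oate (4α-CH3, 4β-CO2CH3) | COC(=O)[C@@]1(C)CCC[C@]2(C)[C@@H](CCO[Si](c3ccccc3)(c3ccccc3)C(C)(C)C)C(C)=CC[C@@H]12 | intermediate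
23 | methyl 12-(tert-butyldiphenylsilyloxy)-7α,8α-dihydroxy-13,14,15,16-tetranorlabdan-19-oate | COC(=O)[C@@]1(C)CCC[C@]2(C)[C@@H](CCO[Si](c3ccccc3)(c3ccccc3)C(C)(C)C)[C@](C)(O)[C@H](O)C[C@@H]12 | intermediate
24 | methyl 7α,8α,12-trihydroxy-13,14,15,16-tetranorlabdan-19-oate | COC(=O)[C@@]1(C)CCC[C@]2(C)[C@@H](CCO)[C@](C)(O)[C@H](O)C[C@@H]12 | intermediate
25 | methyl 7α,8α-dihydroxy-12-iodo-13,14,15,16-tetranorlabdan-19-oate | COC(=O)[C@@]1(C)CCC[C@]2(C)[C@@H](CCI)[C@](C)(O)[C@H](O)C[C@@H]12 | intermediate
26 | methyl 7α,8α-dihydroxylabda-13(16),14-dien-19-oate | COC(=O)[C@@]1(C)CCC[C@]2(C)[C@@H](CCC(=C)C=C)[C@](C)(O)[C@H](O)C[C@@H]12 | intermediate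
27 | labda-13(16),14-diene-7α,8α,19-triol | OC[C@@]1(C)CCC[C@]2(C)[C@@H](CCC(=C)C=C)[C@](C)(O)[C@H](O)C[C@@H]12 | intermediate
28 | (E)-4-acetoxycinnamic acid | CC(=O)Oc1ccc(/C=C/C(=O)O)cc1 | starting material
29 | 19-O-[(E)-4-acetoxycinnamoyl]labda-13(16),14-diene-7α,8α,19-triol | CC(=O)Oc1ccc(/C=C/C(=O)OC[C@@]2(C)CCC[C@]3(C)[C@@H](CCC(=C)C=C)[C@](C)(O)[C@H](O)C[C@@H]23)cc1 | intermediate
30 | 19-O-[(E)-4-hydroxycinnamoyl]labda-13(16),14-diene-7α,8α,19-triol (CNP0254560.2) | C=CC(=C)CC[C@H]1[C@](C)(O)[C@H](O)C[C@H]2[C@@](C)(COC(=O)/C=C/c3ccc(O)cc3)CCC[C@@]21C | target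

**Step count and risks**

Total step count: 20. Longest linear sequence: 18 steps (steps 1, 2, 4 and 6 to 20).

Steps most likely to fail:

1. Step 6. The Michael closure is reversible and may not go to completion at the hindered C5; the mono-deprotonated salt may also collapse to the cyclopropane diester before the ylide forms, and Z selectivity may erode. Fallback (irreversible addition–elimination at C5 in place of Michael addition and enolate trapping): setting out from 9, conjugate addition of thiophenol (PhSH, Et3N, CH2Cl2) should give the 3-(phenylthio) ketone F1, and chlorination–dehydrochlorination (N-chlorosuccinimide, CCl4, then Et3N) the 3-(phenylthio)enone F2. F2 then takes the place of 9 in the one-flask reaction with ylide 13: Wittig olefination at C1 gives the Z-alkenyl malonate F3, whose malonate adds to C5 and expels thiolate. C1–C2 and C4–C5 are thus again formed in one operation, and the fallback comes back to the route at dienone 16, step 7 no longer being needed.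

2. Step 4. The trisubstituted enal may react too slowly with the diene, and shielding of one diene face by the auxiliary may be incomplete. Fallback (catalyst control in place of auxiliary control): setting out from 7, Diels-Alder reaction with 2-(triisopropylsilyloxy)buta-1,3-diene under a chiral oxazaborolidinium catalyst ((R)-1-(2-methylphenyl)-3,3-diphenyltetrahydro-1H,3H-pyrrolo[1,2-c][1,3,2]oxazaborole protonated by HNTf2, CH2Cl2, −78 °C) should give the silyl enol ether aldehyde F4 with the silyloxy carbon para to C10. Saegusa–Ito oxidation (Pd(OAc)2, MeCN) then introduces the C5=C6 bond, and the fallback comes back to the route at 9.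

3. Step 11. The C7=C8 double bond may be over-reduced or migrate towards C8=C9, and hydrogen may reach C5 from the wrong face. Fallback (dissolving-metal reduction of the enone in place of diene hydrogenation): setting out from 17, Li in liquid NH3/THF with t-BuOH at −78 °C should reduce the enone with axial protonation at C5 to the trans-fused ketone F5. Tf2O with 2,6-di-tert-butyl-4-methylpyridine then gives the more substituted enol triflate F6, and formate reduction (Pd(OAc)2, PPh3, HCO2H, Bu3N) the 1,7-diene F7. Hydrogenation with RhCl(PPh3)3 saturates only the disubstituted C1=C2 bond, and the fallback comes back to the route at 20.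

**Further compounds**

F1 | step 6 | 6-[2-(tert-butyldiphenylsilyloxy)ethyl]-1-methyl-4-oxo-2-(phenylsulfanyl)cyclohexane-1-carbaldehyde (C1 and C6 as in 9) | O=C[C@@]1(C)C(Sc2ccccc2)CC(=O)C[C@@H]1CCO[Si](c1ccccc1)(c1ccccc1)C(C)(C)C
F2 | step 6 | 6-[2-(tert-butyldiphenylsilyloxy)ethyl]-1-methyl-4-oxo-2-(phenylsulfanyl)cyclohex-2-ene-1-carbaldehyde (C1 and C6 as in 9) | O=C[C@@]1(C)C(Sc2ccccc2)=CC(=O)C[C@@H]1CCO[Si](c1ccccc1)(c1ccccc1)C(C)(C)C
F3 | step 6 | dimethyl 2-{(2Z)-3-[6-(2-(tert-butyldiphenylsilyloxy)ethyl)-1-methyl-4-oxo-2-(phenylsulfanyl)cyclohex-2-en-1-yl]prop-2-en-1-yl}malonate | COC(=O)C(C/C=C\[C@@]1(C)C(Sc2ccccc2)=CC(=O)C[C@@H]1CCO[Si](c1ccccc1)(c1ccccc1)C(C)(C)C)C(=O)OC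
F4 | step 4 | 6-[2-(tert-butyldiphenylsilyloxy)ethyl]-1-methyl-4-(triisopropylsilyloxy)cyclohex-3-ene-1-carbaldehyde (C1 and C6 as in 9) | O=C[C@@]1(C)CC=C(O[Si](C(C)C)(C(C)C)C(C)C)C[C@@H]1CCO[Si](c1ccccc1)(c1ccccc1)C(C)(C)C
F5 | step 11 | dimethyl 12-(tert-butyldiphenylsilyloxy)-7-oxo-13,14,15,16-tetranorlabd-1-ene-18,19-dioate (5α-H, 8α-CH3) | COC(=O)C1(C(=O)OC)CC=C[C@]2(C)[C@@H](CCO[Si](c3ccccc3)(c3ccccc3)C(C)(C)C)[C@H](C)C(=O)C[C@@H]12
F6 | step 11 | dimethyl 12-(tert-butyldiphenylsilyloxy)-7-(trifluoromethylsulfonyloxy)-13,14,15,16-tetranorlabda-1,7-diene-18,19-dioate | COC(=O)C1(C(=O)OC)CC=C[C@]2(C)[C@@H](CCO[Si](c3ccccc3)(c3ccccc3)C(C)(C)C)C(C)=C(OS(=O)(=O)C(F)(F)F)C[C@@H]12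
F7 | step 11 | dimethyl 12-(tert-butyldiphenylsilyloxy)-13,14,15,16-tetranorlabda-1,7-diene-18,19-dioate | COC(=O)C1(C(=O)OC)CC=C[C@]2(C)[C@@H](CCO[Si](c3ccccc3)(c3ccccc3)C(C)(C)C)C(C)=CC[C@@H]12
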